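Assumption: isoprene, 3-methylfuran-2(5H)-one and both antipodes of the sulfinamide–phosphine ligand are taken as purchasable; operations run in one flask without isolation count as one step.

**Retrosynthetic overview**
- The benzene ring is bought: resacetophenone 1 (→ bromide 2) already carries the acetyl group, the future 6-OH and the future ring oxygen.
- O1–C2 and C3–C3a are cut together: 2 + isoprene 3 → (S)-6-hydroxytremetone 4 by enantioselective Heck/Tsuji–Trost heteroannulation. This closes the dihydrofuran ring, the only ring formed, and sets C2.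
- The acyl part comes from butenolide 5, whose ring fixes the Z alkene: 5 → salts 6 and 7 → acetoxy acid 8.
- Key disconnection: the C3–O ester bond is cut back to the benzylic C3–H of 4. DDQ dearomatizes the phenol to para-quinone methide 9, and 8 adds anti to the isopropenyl group to give target 10 directly.
- C2 keeps its geometry from 4 to 10; the descriptor changes from S to R only because the new C3 oxygen raises the CIP rank of C3.

**Step 1**
Reactants: 1 2,4-dihydroxyacetophenone (resacetophenone)
Product: 2 1-(5-bromo-2,4-dihydroxyphenyl)ethan-1-one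
Conditions: NBS (1.0 equiv), MeCN, 0 → 20 °C
Reagents that add atoms: N-bromosuccinimide, O=C1CCC(=O)N1Br
Why: Electrophilic aromatic bromination; C5 (para to the chelated 2-OH, ortho to the 4-OH) is the most activated unhindered site while C3 is flanked by both hydroxyls, so one equivalent gives the 5-bromide, and no stereocentre is formed.

**Step 2**
Reactants: 2 1-(5-bromo-2,4-dihydroxyphenyl)ethan-1-one; 3 isoprene (2-methylbuta-1,3-diene)
Product: 4 1-[(2S)-6-hydroxy-2-(prop-1-en-2-yl)-2,3-dihydro-1-benzofuran-5-yl]ethan-1-one ((S)-6-hydroxytremetone)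
Conditions: Pd2(dba)3 (2.5 mol %), chiral sulfinamide–monophosphine ligand of the TY-Phos class (10 mol %, antipode giving 2S), PhONa (2.2 equiv), isoprene (5 equiv), CH2Cl2, 40 °C, sealed tube
Reagents that add atoms: none
Why: Enantioselective Heck/Tsuji–Trost (Larock-type) heteroannulation of a 1,3-diene: zerovalent palladium inserts into the C–Br bond, the aryl group adds to the unsubstituted vinyl terminus of isoprene, and the phenoxide ortho to the new bond attacks the internal carbon of the π-allyl complex inside the chiral ligand pocket, closing the dihydrofuran ring and setting C2 as S.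

**Step 3**
Reactants: 5 3-methylfuran-2(5H)-one
Product: 8 (2Z)-4-(acetyloxy)-2-methylbut-2-enoic acid, via potassium (2Z)-4-hydroxy-2-methylbut-2-enoate 6 (not isolated), via potassium (2Z)-4-(acetyloxy)-2-methylbut-2-enoate 7 (not isolated)
Conditions: KOH (1.00 equiv), H2O, 0 → 20 °C; freeze-dry; vinyl acetate (3 equiv), K2CO3 (0.2 equiv), DMSO, 40 °C; then cold aq KHSO4 to pH 3, EtOAc
Reagents that add atoms: potassium hydroxide, [K+].[OH-]; vinyl acetate, C=COC(C)=O
Why: Lactone saponification followed by base-catalysed transesterification with an enol ester: the ring fixes the Z alkene, vinyl acetate cannot activate the carboxylate (so the lactone cannot re-form) while the alkoxide is acetylated irreversibly with loss of acetaldehyde, and acid is added only after the hydroxyl is capped; no stereocentre is formed.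

**Step 4**
Reactants: 4 1-[(2S)-6-hydroxy-2-(prop-1-en-2-yl)-2,3-dihydro-1-benzofuran-5-yl]ethan-1-one; 8 (2Z)-4-(acetyloxy)-2-methylbut-2-enoic acid
Product: 10 (2R,3S)-5-acetyl-6-hydroxy-2-(prop-1-en-2-yl)-2,3-dihydro-1-benzofuran-3-yl (2Z)-4-(acetyloxy)-2-methylbut-2-enoate, via para-quinone methide 9 (not isolated)
Conditions: DDQ (1.05 equiv), 8 (3 equiv), 4 Å molecular sieves, CH2Cl2, 0 → 20 °C, dark; cold aq NaHCO3/sodium ascorbate quench
Reagents that add atoms: none
Why: Proposed new method: DDQ removes hydride from the C3–H bond that is para to the free 6-OH and ortho to O1, dearomatizing the phenol to para-quinone methide 9; excess acid 8 protonates the quinone oxygen and its carboxylate adds to C3 from the face opposite the C2 isopropenyl group, restoring the arene and setting the 2,3-trans (3S) centre before C2–H loss to the benzofuran can compete at low temperature; the closest known reaction types are DDQ benzylic C–H oxidation with oxygen nucleophiles (trans-selective C4 functionalization of flavans) and DDQ-mediated oxidative coupling of benzylic C–H bonds with carboxylic acids.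

**Compound list**
1 | 2,4-dihydroxyacetophenone | CC(=O)c1ccc(O)cc1O | starting material
2 | 1-(5-bromo-2,4-dihydroxyphenyl)ethan-1-one | CC(=O)c1cc(Br)c(O)cc1O | intermediate
3 | isoprene | C=CC(C)=C | starting material
4 | 1-[(2S)-6-hydroxy-2-(prop-1-en-2-yl)-2,3-dihydro-1-benzofuran-5-yl]ethan-1-one | C=C(C)[C@H]1Oc2cc(O)c(C(C)=O)cc2C1 | intermediate
5 | 3-methylfuran-2(5H)-one | CC1=CCOC1=O | starting material
6 | potassium (2Z)-4-hydroxy-2-methylbut-2-enoate | O=C([O-])/C(C)=C\CO.[K+] | intermediate
7 | potassium (2Z)-4-(acetyloxy)-2-methylbut-2-enoate | O=C([O-])/C(C)=C\COC(C)=O.[K+] | intermediate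
8 | (2Z)-4-(acetyloxy)-2-methylbut-2-enoic acid | OC(=O)/C(C)=C\COC(C)=O | intermediate
9 | (2S)-5-acetyl-2-(prop-1-en-2-yl)-1-benzofuran-6(2H)-one (para-quinone methide) | C=C(C)[C@H]1OC2=CC(=O)C(C(C)=O)=CC2=C1 | intermediate
10 | (2R,3S)-5-acetyl-6-hydroxy-2-(prop-1-en-2-yl)-2,3-dihydro-1-benzofuran-3-yl (2Z)-4-(acetyloxy)-2-methylbut-2-enoate | C=C(C)[C@H]1Oc2cc(O)c(C(C)=O)cc2[C@@H]1OC(=O)/C(C)=C\COC(C)=O | target

**Step count**
Total: 4 steps. Longest linear sequence: 3 steps (1 → 2 → 4 → 10); the acid branch is one step.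

**Steps most likely to fail**

Step 4. The quinone methide 9 can lose its C2–H and aromatize to the benzofuran (euparin), which is the usual outcome of DDQ on dihydrobenzofurans, or the acid may add too slowly. The fallback sets out from 2 and comes back at 10; it installs the C3 oxygen by alkene oxidation instead of C–H oxidation.
- Suzuki–Miyaura coupling of 2 with (E)-(3-methylbuta-1,3-dien-1-yl)boronic acid pinacol ester (Pd(dppf)Cl2, K3PO4, dioxane/H2O, 80 °C) gives 1-{2,4-dihydroxy-5-[(1E)-3-methylbuta-1,3-dien-1-yl]phenyl}ethan-1-one F1.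
- Shi epoxidation with the L-sorbose-derived antipode of the fructose ketone (KHSO5, K2CO3, MeCN/dimethoxymethane/H2O, 0 °C) attacks only the aryl-conjugated E alkene and gives 1-{2,4-dihydroxy-5-[(2S,3S)-3-(prop-1-en-2-yl)oxiran-2-yl]phenyl}ethan-1-one F2.
- In the same basic medium the neighbouring phenoxide opens F2 at its allylic carbon with inversion, giving the trans diol 1-[(2R,3S)-3,6-dihydroxy-2-(prop-1-en-2-yl)-2,3-dihydro-1-benzofuran-5-yl]ethan-1-one F3.
- Yamaguchi esterification of the secondary hydroxyl of F3 with 8 (2,4,6-trichlorobenzoyl chloride, Et3N, DMAP, toluene, 20 °C; the chelated phenol is much less reactive, and room temperature avoids Z → E isomerization) gives 10.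

Step 2. The free, acidic bromoresorcinol may undergo slow oxidative addition or give low ee. The fallback sets out from 2 and comes back at 4; it sets C2 by reagent-controlled epoxidation.
- α-Selective Suzuki–Miyaura prenylation of 2 with 3-methylbut-2-en-1-ylboronic acid pinacol ester (Pd(OAc)2, bulky biaryl phosphine, K3PO4, THF/H2O) gives 1-[2,4-dihydroxy-5-(3-methylbut-2-en-1-yl)phenyl]ethan-1-one F4.
- Shi epoxidation (the D-fructose-derived ketone is the one expected to give the R epoxide; KHSO5, K2CO3, MeCN/dimethoxymethane/H2O, 0 °C) gives 1-(5-{[(2R)-3,3-dimethyloxiran-2-yl]methyl}-2,4-dihydroxyphenyl)ethan-1-one F5.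
- The phenoxide opens F5 in the same pot by 5-exo attack with inversion, giving 1-[(2S)-6-hydroxy-2-(2-hydroxypropan-2-yl)-2,3-dihydro-1-benzofuran-5-yl]ethan-1-one F6.
- Dehydration of the tertiary alcohol (SOCl2, pyridine, −20 °C, aqueous work-up) gives 4.

Step 3. O-acetylation of 6 may be incomplete, and any unacetylated material returns to lactone 5 on acidification. The fallback sets out from 6 and comes back at 8; it masks the carboxylate as an ester before acetylation.
- Alkylation of 6 with 4-methoxybenzyl chloride (NaI cat., DMF, 20 °C) gives 4-methoxybenzyl (2Z)-4-hydroxy-2-methylbut-2-enoate F7.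
- Immediate acetylation (Ac2O, pyridine, 0 °C) gives 4-methoxybenzyl (2Z)-4-(acetyloxy)-2-methylbut-2-enoate F8.
- Cleavage of the ester with CF3CO2H/Et3SiH in CH2Cl2 at 0 °C gives 8.

**Further compounds**
F1 | step 4 | 1-{2,4-dihydroxy-5-[(1E)-3-methylbuta-1,3-dien-1-yl]phenyl}ethan-1-one | CC(=O)c1cc(/C=C/C(C)=C)c(O)cc1O
F2 | step 4 | 1-{2,4-dihydroxy-5-[(2S,3S)-3-(prop-1-en-2-yl)oxiran-2-yl]phenyl}ethan-1-one | CC(=O)c1cc([C@@H]2O[C@H]2C(C)=C)c(O)cc1O
F3 | step 4 | 1-[(2R,3S)-3,6-dihydroxy-2-(prop-1-en-2-yl)-2,3-dihydro-1-benzofuran-5-yl]ethan-1-one | C=C(C)[C@H]1Oc2cc(O)c(C(C)=O)cc2[C@@H]1O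
F4 | step 2 | 1-[2,4-dihydroxy-5-(3-methylbut-2-en-1-yl)phenyl]ethan-1-one | CC(=O)c1cc(CC=C(C)C)c(O)cc1O
F5 | step 2 | 1-(5-{[(2R)-3,3-dimethyloxiran-2-yl]methyl}-2,4-dihydroxyphenyl)ethan-1-one | CC(=O)c1cc(C[C@H]2OC2(C)C)c(O)cc1O
F6 | step 2 | 1-[(2S)-6-hydroxy-2-(2-hydroxypropan-2-yl)-2,3-dihydro-1-benzofuran-5-yl]ethan-1-one | CC(C)(O)[C@H]1Oc2cc(O)c(C(C)=O)cc2C1
F7 | step 3 | 4-methoxybenzyl (2Z)-4-hydroxy-2-methylbut-2-enoate | COc1ccc(COC(=O)/C(C)=C\CO)cc1
F8 | step 3 | 4-methoxybenzyl (2Z)-4-(acetyloxy)-2-methylbut-2-enoate | COc1ccc(COC(=O)/C(C)=C\COC(C)=O)cc1
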